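(Readings and results are calculated for substances that don't exist, and the scatter is random.)

Read the maple run late, at 12 min and 15 min: these two readings of target average 0.222 M and show no rise. Divide that level by the starting material and the partner left, each reckoned as its charge less the target made. This gives the plateau quotient K, here 0.581 M⁻¹.

| flask | starting material | partner | target | time |
|---|---|---|---|---|
| maple | 0.800 M | 0.880 M |  |  |
| birch | 0.320 M | 0.400 M |  |  |
| elm | 0.800 M | 0.880 M | 0.240 M |  |
| larch | 0.800 M | 0.180 M |  | 15 min |

- maple run (time / min: [target] / M): 0.67: 0.048; 2.0: 0.090; 3.9: 0.125; 6.1: 0.155; 8.8: 0.195; 12: 0.225; 15: 0.218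
- birch run (time / min: [target] / M): 0.67: 0.006; 2.0: 0; 3.9: 0.020; 6.1: 0.028; 8.8: 0.052; 12: 0.058; 15: 0.047
- elm run (time / min: [target] / M): 0.67: 0.248; 2.0: 0.292; 3.9: 0.317; 6.1: 0.336; 8.8: 0.355; 12: 0.333; 15: 0.349

(scatter of a reading: 0.01 M)

- Overall: starting material + partner -> target.
- Constant volume, constant temperature.
- A reading of a species includes what of it is bound.

- target in the larch run at 15 min, as a share of the starting material charged

Test K on the other runs. The last two birch readings give 0.565 M⁻¹. The last two elm readings give 0.626 M⁻¹, with the target gained subtracted from both charges. So my reckoning carries one K.

In the larch run, partner is the limiting reagent, 0.180 M against 0.800 M of starting material. Fold the charge into one number. The split number B is K times the starting material left, and it states target over partner left at the plateau. Take B = 1 as the zero of the scale: partner is shared evenly. At the larch charge B is 0.465, so the share of partner turned is B/(1+B), giving 0.0571 M. Subtract that from the starting material: B becomes 0.432. Then target is 0.0543 M, or 6.79% of the starting material. This assumes a level by 15 min, and the larch charge has less partner than the birch charge, so it lies outside the tested span.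

The forecast says 7%, with a range of 5.7% to 8.2%: “So K ≈ 0.62 M⁻¹ holds across a wide concentration range.” My figure of 6.79% lies slightly below it.

    starting material + 2 partner → target + partner (0.8100 M⁻² min⁻¹)
    target + partner → side product (0.2136 M⁻¹ min⁻¹)
    2 partner ⇌ idle reagent dimer, settled at all times (4.770 M⁻¹)

The larch run gives 6.67% at 15 min, or 0.0533 M of target. Its target over the partner charge less that target is 0.421, against B of 0.432. Now use B on the elm run, with 0.0160 M made in both it and the maple run. B there is 0.456. Take the open part of the way to the level as 1 minus target over B times the partner charge less the amount made. That puts the elm run at 0.365 of the maple rate. The elm run goes faster than that, at 0.65 of the maple rate.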